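**Retrosynthesis**
- The target is a 2,3-trans-2-aryl-3-(hydroxymethyl)-4-aroyl tetrahydrofuran. Its only ring is formed last, by anodic oxidation of ring-A phenol diol-ketone **10** to a p-quinone methide that is trapped 5-exo by C9'-OH (C7–O bond, C7 set trans to C8).
- **10** comes from bis-benzyl ether triol **8** by selective benzylic oxidation and debenzylation. **8** comes from the Reformatsky adduct **7** (C8'–C7' bond) by LiAlH4 reduction.
- **7** comes from α-bromo ester **5** plus aldehyde **6**. **5** comes from the Seebach anti-alkylation product **4**, whose C3 becomes C8 (R).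
- The (S)-malate carbinol carbon directs C8 and is erased at the bromide stage. C7 and C8' are then controlled by C8 (ring closure, then enolisation).

Assumptions: Seebach alkylation of the (S)-malate dianion with benzyl bromide **2** gives the 2,3-anti (2S,3R) adduct, as for other alkyl halides. Compounds **1** and **6** are commercially available. The 3,4-trans isomer of the final α-aroyl THF is the thermodynamic one.

**Step 1**
Reactants: **1** (4-(benzyloxy)-3,5-dimethoxyphenyl)methanol
Product: **2** 5-(bromomethyl)-2-(benzyloxy)-1,3-dimethoxybenzene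
Conditions: PBr3, Et2O, 0 °C, 30 min; use crude at once
Reagents that add atoms: PBr3, BrP(Br)Br
Why: Electron-rich benzylic alcohols convert cleanly to bromides with PBr3; no stereocenter is involved.

**Step 2**
Reactants: **2**; **3** dimethyl (S)-malate (dimethyl L-malate)
Product: **4** dimethyl (2S,3R)-3-[(4-benzyloxy-3,5-dimethoxyphenyl)methyl]-2-hydroxybutanedioate
Conditions: LDA (2.2 equiv), THF, −78 → −20 °C to form the dianion; then **2**, −78 → −20 °C
Reagents that add atoms: none
Why: Seebach diastereoselective alkylation of the chelated malate dianion; the electrophile attacks anti to the C2 alkoxide, so C3 is created as R, which becomes C8 of the target.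

**Step 3**
Reactants: **4**
Product: **5** dimethyl (2R,3S)-2-bromo-3-[(4-benzyloxy-3,5-dimethoxyphenyl)methyl]butanedioate
Conditions: PPh3, CBr4, CH2Cl2, 0 °C → rt
Reagents that add atoms: CBr4, BrC(Br)(Br)Br
Why: Appel bromination is neutral and proceeds with SN2 inversion at C2. That centre is erased in the next step, so only the retained C3 configuration matters.

**Step 4**
Reactants: **5**; **6** 4-(benzyloxy)-3,5-dimethoxybenzaldehyde
Product: **7** dimethyl 2-[(4-benzyloxy-3,5-dimethoxyphenyl)(hydroxy)methyl]-3-[(4-benzyloxy-3,5-dimethoxyphenyl)methyl]butanedioate, with C8 (R) defined. It is a mixture at C7'/C8' and may partly lactonise.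
Conditions: Zn dust (TMSCl-activated), THF, 50 °C; then aq. NH4Cl
Reagents that add atoms: none
Why: A Reformatsky aldol forms the C8'–C7' bond. The new C7'/C8' centres are not needed, since C7' is oxidised in Step 6 and C8' is later equilibrated.

**Step 5**
Reactants: **7**
Product: **8** (2R)-2-{[(4-benzyloxy-3,5-dimethoxyphenyl)methyl]}-3-[(4-benzyloxy-3,5-dimethoxyphenyl)(hydroxy)methyl]butane-1,4-diol, with C8 (R) retained
Conditions: LiAlH4, THF, 0 °C → rt
Reagents that add atoms: none
Why: Hydride reduction takes both esters, and any lactone, to the triol. The benzyl ethers and the C8 stereocentre are unaffected.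

**Step 6**
Reactants: **8**
Product: **9** 4-hydroxy-1-(4-benzyloxy-3,5-dimethoxyphenyl)-2-(hydroxymethyl)-3-[(4-benzyloxy-3,5-dimethoxyphenyl)methyl]butan-1-one, with C8 (R) defined
Conditions: activated MnO2 (15 equiv), CH2Cl2, rt, 6 h
Reagents that add atoms: none
Why: MnO2 oxidises the electron-rich secondary benzylic alcohol selectively to the aryl ketone and leaves the primary aliphatic alcohols alone.

**Step 7**
Reactants: **9**
Product: **10** 4-hydroxy-1-(4-hydroxy-3,5-dimethoxyphenyl)-2-(hydroxymethyl)-3-[(4-hydroxy-3,5-dimethoxyphenyl)methyl]butan-1-one, with C8 (R) defined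
Conditions: H2 (1 atm), 10% Pd/C, EtOAc/EtOH, rt, 2 h
Reagents that add atoms: none
Why: Hydrogenolysis removes both aryl benzyl ethers; the aryl ketone survives short neutral hydrogenolysis. Ring A now has the free syringyl phenol needed for quinone-methide formation.

**Step 8**
Reactants: **10**
Product: **11** (4-hydroxy-3,5-dimethoxyphenyl)[(3S,4R,5S)-5-(4-hydroxy-3,5-dimethoxyphenyl)-4-(hydroxymethyl)oxolan-3-yl]methanone (target)
Conditions: undivided cell, graphite anode, Pt cathode, constant current (about 2.2 F/mol), Et4NBF4 (0.1 M), 2,6-lutidine (3 equiv), MeCN/HFIP 3:1, 25 °C; then Et3N (5 equiv), 25 °C, 2 h (one pot)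
Reagents that add atoms: none (electrons only; H2 evolves at the cathode)
Why: Proposed new method: the ring-A 4-alkyl-2,6-dimethoxyphenol oxidises at about +1.0 V vs SCE, well below the 4-acylphenol ring B, and loses 2e⁻/2H⁺ to the p-quinone methide at C7. The tethered C9'-OH adds 5-exo to C7 (the 4-exo closure by C9-OH is disfavoured), anti to the C8 CH2OH, which sets 2,3-trans; the cathode reduces H+ to H2, so no chemical oxidant is used. The ketone-acidified C8'-H then equilibrates with Et3N to the 3,4-trans isomer. The closest known reactions are DDQ- or anodic quinone-methide formation from 4-alkylphenols with intramolecular alcohol capture (Swenton/Kita type) and the quinone-methide trapping seen in lignin β–β coupling; here it is applied to a free syringyl CH2 in a β-hydroxy aryl-ketone diol, where it has not been shown.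

**Compound list**

| No. | Name | SMILES | Role |
|---|---|---|---|
| 1 | (4-(benzyloxy)-3,5-dimethoxyphenyl)methanol | OCc1cc(OC)c(OCc2ccccc2)c(OC)c1 | starting material |
| 2 | 2-(benzyloxy)-5-(bromomethyl)-1,3-dimethoxybenzene | BrCc1cc(OC)c(OCc2ccccc2)c(OC)c1 | intermediate |
| 3 | dimethyl (S)-malate | COC(=O)C[C@H](O)C(=O)OC | starting material |
| 4 | dimethyl (2S,3R)-2-hydroxy-3-(arylmethyl)succinate | COC(=O)[C@H](Cc1cc(OC)c(OCc2ccccc2)c(OC)c1)[C@H](O)C(=O)OC | intermediate |
| 5 | dimethyl (2R,3S)-2-bromo-3-(arylmethyl)succinate | COC(=O)[C@H](Cc1cc(OC)c(OCc2ccccc2)c(OC)c1)[C@@H](Br)C(=O)OC | intermediate |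
| 6 | 4-(benzyloxy)-3,5-dimethoxybenzaldehyde | O=Cc1cc(OC)c(OCc2ccccc2)c(OC)c1 | starting material |
| 7 | Reformatsky adduct (C8 defined; C7', C8' mixture) | COC(=O)[C@H](Cc1cc(OC)c(OCc2ccccc2)c(OC)c1)C(C(O)c1cc(OC)c(OCc2ccccc2)c(OC)c1)C(=O)OC | intermediate |
| 8 | bis-benzyl triol | OC[C@H](Cc1cc(OC)c(OCc2ccccc2)c(OC)c1)C(C(O)c1cc(OC)c(OCc2ccccc2)c(OC)c1)CO | intermediate |
| 9 | bis-benzyl keto diol | OC[C@H](Cc1cc(OC)c(OCc2ccccc2)c(OC)c1)C(C(=O)c1cc(OC)c(OCc2ccccc2)c(OC)c1)CO | intermediate |
| 10 | diphenol keto diol | OC[C@H](Cc1cc(OC)c(O)c(OC)c1)C(C(=O)c1cc(OC)c(O)c(OC)c1)CO | intermediate |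
| 11 | target (3S,4R,5S)-oxolane | COc1cc(C(=O)[C@@H]2CO[C@H](c3cc(OC)c(O)c(OC)c3)[C@H]2CO)cc(OC)c1O | target |

**Totals**
- Total steps: 8.
- Longest linear sequence: 8 (1 → 2 → 4 → 5 → 7 → 8 → 9 → 10 → 11).

**Three steps most likely to fail**
1. **Step 8 (proposed new anodic cyclisation).** Risks are over-oxidation of the product's still-electron-rich ring A, elimination of the quinone methide to the C7=C8 styrene, and poor dr.
   - Fallback: oxidise **10** with DDQ in MeOH to the C7 methyl ether (quinone methide trapped by solvent), then ionise the syringyl benzylic ether with CSA in HFIP so that C9'-OH closes the THF under thermodynamic control. Finish with Et3N equilibration of C8'. This is a stepwise ionic etherification built from known reactions.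
2. **Step 4 (Reformatsky with a hindered α-bromo succinate and an electron-rich aldehyde).** Risks are elimination to the alkylidene succinate and epimerisation at C3.
   - Fallback: Ni-catalysed reductive cross-electrophile acylation of **5** with the S-2-pyridyl thioester of 4-benzyloxy-3,5-dimethoxybenzoic acid, giving the β-keto ester directly, then the same LiAlH4/MnO2 sequence.
3. **Step 2 (alkylation with a very electron-rich, ionisation-prone benzyl bromide).** Risks are SN1 self-condensation and lower dr.
   - Fallback: Seebach aldol of the (S)-malate dianion with aldehyde **6** to form the C3–C7 bond, followed by Et3SiH/TFA ionic deoxygenation of the benzylic carbinol, which converges both carbinol epimers.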